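**Retrosynthetic overview**
- The depside ester C(=O)–O bond between the ring A acyl carbon and O4 of ring B is cut last. This gives 5-chloro-2-hydroxy-4-methoxy-3,6-dimethylbenzoic acid and methyl 2,4-dihydroxy-3,5,6-trimethylbenzoate, which are joined at the unchelated 4-OH.
- The strategy rests on ring B, a hexasubstituted benzene with CO2Me at C1, oxygen at C2 and C4 (1,3-related) and methyl at C3, C5 and C6. This is the pattern of a 2,4-dioxocyclohexane-1-carboxylate, so ring B is built saturated with every substituent in place and dehydrogenated afterwards.
- The saturated ring is opened at C1–C6 (Michael) and C2–C3 (Claisen). Dimethyl malonate supplies C1, C2 and the ester; (E)-4-methylhex-4-en-3-one supplies C3–C6 and all three methyls. The enone comes from pentan-3-one and acetaldehyde.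
- Ring A is not constructed: atraric acid supplies it, adjusted by 4-O-methylation, chlorination at C5 and ester cleavage.
- Ring order: the ring B carbocycle is closed in step 3 and aromatised in step 4; ring A is bought as an arene; the two are esterified in step 8.

Key step: step 3

Remark on the chemistry: the target has no stereocentre and the aryl ester axis is taken as freely rotating, so no stereochemical control is needed; the sp3 centres made on the way are all erased.

**Step 1**
Reactants: 1 pentan-3-one; 2 acetaldehyde
Product: 3 5-hydroxy-4-methylhexan-3-one (racemic syn/anti mixture)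
Conditions: cat. KOH, MeOH, 0–5 °C, 1 in excess, slow addition of 2
Reagents that add atoms: none
Why: Base-catalysed crossed aldol addition, in which the excess ketone enolate should intercept acetaldehyde as it is added and hold back its self-condensation; the two new stereocentres form as a mixture that does not matter because step 2 destroys both.

**Step 2**
Reactants: 3 5-hydroxy-4-methylhexan-3-one
Product: 4 (E)-4-methylhex-4-en-3-one
Conditions: cat. p-TsOH·H2O, cyclohexane, reflux (Dean–Stark); distillation
Reagents that add atoms: none
Why: Acid-catalysed dehydration of a β-hydroxy ketone (completion of the aldol condensation) with azeotropic removal of water should give the conjugated trisubstituted enone as the thermodynamically preferred E isomer.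

**Step 3**
Reactants: 4 (E)-4-methylhex-4-en-3-one; 5 dimethyl malonate
Product: 7 methyl 2-hydroxy-3,5,6-trimethyl-4-oxocyclohex-2-ene-1-carboxylate (diastereomer mixture), via keto diester Michael adduct 6 (not isolated)
Conditions: NaOMe (1.1 equiv), MeOH, rt → reflux; then cold aq. HCl to pH 2
Reagents that add atoms: none
Why: Methoxide deprotonates 5, whose stabilised anion adds 1,4 to the β-carbon of 4 (ring bond C1–C6) to give 6; proton exchange in methanol then populates the enolate at the ethyl CH2, which attacks one malonate ester carbonyl and expels methoxide (ring bond C2–C3). The closest known reaction type is the Michael–Claisen (Dieckmann-type) annulation of malonates with enones, as in the dimedone synthesis and the preparation of dihydroresorcylates from alkenyl ethyl ketones. The ring closes in a 6-(enolexo)-exo-trig mode. The sp3 centres C1, C5 and C6 form under equilibrating conditions as a mixture and need no control, since all three become aromatic carbons in step 4. The selectivity needed is regiochemical: the alternative enolate at ring C5 could reach an ester carbonyl only by closing a four-membered ring, and 1,2-addition and retro-Michael reaction are reversible, so the material should drain into the six-membered β-dicarbonyl, whose deprotonation at C3 by methoxide drives the sequence. The α-methyl group of 4 slows the conjugate addition, which is why prolonged reflux is planned.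

**Step 4**
Reactants: 7 methyl 2-hydroxy-3,5,6-trimethyl-4-oxocyclohex-2-ene-1-carboxylate
Product: 9 methyl 2,4-dihydroxy-3,5,6-trimethylbenzoate, via 3-bromo-2,4-dione 8 (not isolated)
Conditions: Br2 (1.0 equiv), AcOH, 15 °C → 70 °C
Reagents that add atoms: none
Why: Halogenation–dehydrohalogenation aromatisation of a dihydroresorcylate, in which the enolised 1,3-dione is brominated at C3 to give 8, HBr relays the bromine to an enolisable α-position, loss of HBr toward C6 and enolisation give the arene, and no nuclear bromination can follow because every ring carbon of 9 is substituted.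

**Step 5**
Reactants: 10 methyl 2,4-dihydroxy-3,6-dimethylbenzoate (atraric acid)
Product: 11 methyl 2-hydroxy-4-methoxy-3,6-dimethylbenzoate
Conditions: MeI (1.1 equiv), K2CO3 (1.1 equiv), acetone, reflux
Reagents that add atoms: iodomethane, CI
Why: Williamson ether synthesis that should be selective for the more acidic, non-hydrogen-bonded 4-OH, while the 2-OH chelated to the ester carbonyl stays free with one equivalent of base and alkylating agent.

**Step 6**
Reactants: 11 methyl 2-hydroxy-4-methoxy-3,6-dimethylbenzoate
Product: 12 methyl 5-chloro-2-hydroxy-4-methoxy-3,6-dimethylbenzoate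
Conditions: SO2Cl2 (1.05 equiv), CH2Cl2, 0 °C → rt
Reagents that add atoms: sulfuryl chloride, O=S(=O)(Cl)Cl
Why: Electrophilic aromatic chlorination at C5, the only unsubstituted ring position, which is activated para to the 2-OH and ortho to the 4-OMe; one equivalent of reagent limits ipso attack.

**Step 7**
Reactants: 12 methyl 5-chloro-2-hydroxy-4-methoxy-3,6-dimethylbenzoate
Product: 13 5-chloro-2-hydroxy-4-methoxy-3,6-dimethylbenzoic acid
Conditions: conc. H2SO4, 0 °C → rt; poured onto ice
Reagents that add atoms: water, O
Why: Acylium-type (AAc1) hydrolysis of a 2,6-disubstituted benzoate, in which the ester ionises in cold concentrated acid to an acylium ion stabilised by the ortho-hydroxyl and is hydrated on quenching, avoiding the forcing alkaline conditions that such hindered esters need and keeping the acid cold enough to resist decarboxylation.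

**Step 8**
Reactants: 13 5-chloro-2-hydroxy-4-methoxy-3,6-dimethylbenzoic acid; 9 methyl 2,4-dihydroxy-3,5,6-trimethylbenzoate
Product: 15 methyl 4-[(5-chloro-2-hydroxy-4-methoxy-3,6-dimethylbenzoyl)oxy]-2-hydroxy-3,5,6-trimethylbenzoate (target), via mixed trifluoroacetic anhydride 14 (not isolated)
Conditions: 13, (CF3CO)2O (3 equiv), toluene, rt; then 9, rt → 40 °C; aq. NaHCO3 work-up
Reagents that add atoms: none
Why: Trifluoroacetic anhydride-mediated esterification (mixed anhydride/acylium method for hindered acids), in which 14 ionises toward a linear acylium ion that the unchelated 4-OH of 9 should capture while both chelated ortho-hydroxyls stay free, C-acylation is excluded because ring B has no free position, and any phenol trifluoroacetate is cleaved in the bicarbonate work-up.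

**Compound list**
1 | pentan-3-one | CCC(=O)CC | starting material
2 | acetaldehyde | CC=O | starting material
3 | 5-hydroxy-4-methylhexan-3-one (racemic syn/anti mixture) | CCC(=O)C(C)C(C)O | intermediate
4 | (E)-4-methylhex-4-en-3-one | CCC(=O)/C(C)=C/C | intermediate
5 | dimethyl malonate | COC(=O)CC(=O)OC | starting material
6 | dimethyl 2-(3-methyl-4-oxohexan-2-yl)malonate (diastereomer mixture, not isolated) | CCC(=O)C(C)C(C)C(C(=O)OC)C(=O)OC | intermediate
7 | methyl 2-hydroxy-3,5,6-trimethyl-4-oxocyclohex-2-ene-1-carboxylate (diastereomer mixture) | COC(=O)C1C(C)C(C)C(=O)C(C)=C1O | intermediate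
8 | methyl 3-bromo-3,5,6-trimethyl-2,4-dioxocyclohexane-1-carboxylate (diastereomer mixture, not isolated) | COC(=O)C1C(C)C(C)C(=O)C(C)(Br)C1=O | intermediate
9 | methyl 2,4-dihydroxy-3,5,6-trimethylbenzoate | COC(=O)c1c(C)c(C)c(O)c(C)c1O | intermediate
10 | methyl 2,4-dihydroxy-3,6-dimethylbenzoate (atraric acid) | COC(=O)c1c(C)cc(O)c(C)c1O | starting material
11 | methyl 2-hydroxy-4-methoxy-3,6-dimethylbenzoate | COC(=O)c1c(C)cc(OC)c(C)c1O | intermediate
12 | methyl 5-chloro-2-hydroxy-4-methoxy-3,6-dimethylbenzoate | COC(=O)c1c(C)c(Cl)c(OC)c(C)c1O | intermediate
13 | 5-chloro-2-hydroxy-4-methoxy-3,6-dimethylbenzoic acid | OC(=O)c1c(C)c(Cl)c(OC)c(C)c1O | intermediate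
14 | 5-chloro-2-hydroxy-4-methoxy-3,6-dimethylbenzoic trifluoroacetic anhydride (not isolated) | O=C(OC(=O)C(F)(F)F)c1c(C)c(Cl)c(OC)c(C)c1O | intermediate
15 | methyl 4-[(5-chloro-2-hydroxy-4-methoxy-3,6-dimethylbenzoyl)oxy]-2-hydroxy-3,5,6-trimethylbenzoate | COC(=O)c1c(C)c(C)c(OC(=O)c2c(C)c(Cl)c(OC)c(C)c2O)c(C)c1O | target

Total step count: 8.
Longest linear sequence: 5 steps (steps 1, 2, 3, 4, 8); the ring A branch is steps 5, 6, 7 and joins at step 8.

**Steps most likely to fail**

Step 8. Acyl transfer to the 4-OH of 9, which sits between two methyl groups, may be too slow, so that trifluoroacetylation of the phenol or self-condensation of the hydroxy acid takes over. The coupling would then be run under basic conditions with a protected acid chloride. Setting out from 13, acetylation (Ac2O, pyridine, cat. DMAP, rt, aqueous work-up) would give 2-acetoxy-5-chloro-4-methoxy-3,6-dimethylbenzoic acid F1. Oxalyl chloride with cat. DMF in CH2Cl2 would give 2-acetoxy-5-chloro-4-methoxy-3,6-dimethylbenzoyl chloride F2. The sodium 4-phenoxide of 9 (NaH, one equivalent, THF, 0 °C; the 4-OH para to the ester is the more acidic) would be acylated to methyl 4-[(2-acetoxy-5-chloro-4-methoxy-3,6-dimethylbenzoyl)oxy]-2-hydroxy-3,5,6-trimethylbenzoate F3. Ammonolysis of the acetate (NH3, MeOH, 0 °C), which should spare the doubly ortho-shielded depside ester, would come back to the route at 15.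

Step 4. The bromine may stay locked at the quaternary C3, or be diverted to side-chain bromination or ester cleavage by hot HBr, before HBr is lost toward C6. The dehydrogenation would then be done without halogen. Setting out from 7, heating with Pd/C (10% Pd on carbon) in refluxing mesitylene under a nitrogen sweep, the acceptorless catalytic dehydrogenation known for cyclohexane-1,3-diones, would come back to the route at 9. This fallback makes no new compound (F0).

Step 3. The conjugate addition to the α-methylated, β-substituted enone may stall or revert while methoxide consumes 4 by self-condensation. The donor and acceptor roles of the Michael stage would then be exchanged and the same ring closure kept. Setting out from 2 and 5, Knoevenagel condensation (Ac2O, 80–100 °C, closed vessel) would give dimethyl 2-ethylidenemalonate F4. The lithium enolate of 1 (LiN(iPr)2, THF, −78 °C) would add to this doubly activated acceptor, forming the C5–C6 bond and giving 6, this time isolated. NaOMe in MeOH at reflux, then cold aq. HCl, would close C2–C3 and come back to the route at 7.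

**Further compounds**
F1 | step 8 | 2-acetoxy-5-chloro-4-methoxy-3,6-dimethylbenzoic acid | CC(=O)Oc1c(C)c(OC)c(Cl)c(C)c1C(=O)O
F2 | step 8 | 2-acetoxy-5-chloro-4-methoxy-3,6-dimethylbenzoyl chloride | CC(=O)Oc1c(C)c(OC)c(Cl)c(C)c1C(=O)Cl
F3 | step 8 | methyl 4-[(2-acetoxy-5-chloro-4-methoxy-3,6-dimethylbenzoyl)oxy]-2-hydroxy-3,5,6-trimethylbenzoate | COC(=O)c1c(C)c(C)c(OC(=O)c2c(C)c(Cl)c(OC)c(C)c2OC(C)=O)c(C)c1O
F0 | step 4 | none | none
F4 | step 3 | dimethyl 2-ethylidenemalonate | CC=C(C(=O)OC)C(=O)OC
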